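The numbers in the tables are calculated from invented constants, noise included.

**Short answer.** It stops. You want a quick number for 8.0 min, and dawn and winter, with the same substrate and gas, have levelled off by 4.00 min. Dawn leaves 51.3 % substrate and winter 22.2 %, so more catalyst goes further. The asked time is twice that, so I reckon the stopping point, not a rate.

| flask | substrate | gas phase | free catalyst | remark | time |
|---|---|---|---|---|---|
| dawn | 0.056 M | 3 mM (held) | 0.29 mol% | run made earlier |  |
| winter | 0.056 M | 3 mM (held) | 1.7 mol% | run made earlier |  |
| west | 0.056 M | 3.0 mM (held) | 0.2 mol% |  | 8.0 min |
| north-east | 0.056 M | 3.0 mM (held) | 0.5 mol% |  | 8.0 min |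
| south-east | 0.056 M | 3.0 mM (held) | 1.2 mol% |  | 8.0 min |

- dawn (time / min: substrate / %, product / %): 0.500: 80.3, 19.0; 1.33: 60.4, 39.0; 2.50: 52.8, 47.0; 4.00: 51.3, 47.5
- winter (time / min: substrate / %, product / %): 0.333: 71.0, 28.7; 0.667: 47.7, 50.5; 1.50: 25.9, 72.5; 4.00: 22.2, 77.0

(scatter of a reading: 0.5 percentage points)

1. which of these there is most of at the end, counted by the substrate in it, west (substrate / product)
2. which of these there is most of at the end, counted by the substrate in it, north-east (substrate / product)
3. which of these there is most of at the end, counted by the substrate in it, south-east (substrate / product)
4. amount of the one of these that there is most of at the end, in percent of the substrate charged, west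
5. amount of the one of these that there is most of at the end, in percent of the substrate charged, north-east
6. amount of the one of these that there is most of at the end, in percent of the substrate charged, south-east

- at the start none of the gas is dissolved
- what may be going on: gas phase <-> dissolved gas; substrate + dissolved gas + free catalyst -> free catalyst + product; free catalyst + product -> spent catalyst

**Stop number.** Suppose product kills free catalyst (product poisoning) while free catalyst makes product. Dividing one rate by the other cancels free catalyst and time. If I also freeze c(dissolved gas) at saturation, a quantity L of the fraction s of substrate left at the stop, L = ln(1/s) + s − 1, grows in proportion to the loading. Dawn's last reading gives 0.180, its stop number. Winter reads 0.727, smaller than the 1.06 the loading ratio asks. I take that as the gas sagging below saturation at high loading, so the frozen gas holds best near dawn.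

**My reckoning.** For small L the converted share is about √(2L) − 2L/3. West, scaled from dawn, has L = 0.124, which leaves about 58.5 % substrate. North-east has L = 0.311, which converts about 58.1 %. South-east has L = 0.513 scaled from winter and 0.747 scaled from dawn, too large for that short form, so I solve the definition of L in full and get a conversion between 70.4 % and 78.3 %.

**The forecast.** It says "Conversion stops when the catalyst is gone" and gives west substrate at 56.9 %, north-east product at 57.6 %, south-east product at 71.4 %. Its south-east conversion of about 72.6% stands in the lower part of my range.

**The flask.** West ends with substrate at 57.1 %, north-east with product at 57.5 %, south-east with product at 71.5 %. The forecast stands on each.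

    gas phase ⇌ dissolved gas, rate k1*(csat - [dissolved gas]) (kL = 0.378 s⁻¹)
    substrate + dissolved gas + free catalyst → free catalyst + product (k = 24900 M⁻² s⁻¹)
    free catalyst + product → spent catalyst (k = 0.990 M⁻¹ s⁻¹)

**What would break it.** West's own stop number is 0.131, near the 0.124 scaled from dawn. The forecast's west would turn wrong if product did not kill the catalyst: the west run without that step gives 97.2 % product instead of 42.7 %, and substrate no longer leads.

**Less catalyst.** North-east cut to 0.12 mol% free catalyst scales to L = 0.0747, so about 66.3 % substrate should remain. That neighbour flask, computed, leaves 65 %.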